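(The readings stem from a simulated flask with made-up constants; scatter was added.)

Dawn is judged here by one ratio of rates, with the contents of the flask left aside.

| flask | substrate | reagent | free catalyst | time |
|---|---|---|---|---|
| summer | 0.150 M | 0.225 M | 0.0120 M |  |
| spring | 0.0900 M | 0.165 M | 0.0120 M |  |
| autumn | 0.150 M | 0.110 M | 0.0120 M |  |
| noon | 0.150 M | 0.225 M | 0.0240 M |  |
| dawn | 0.0500 M | 0.225 M | 0.0360 M | 17 h |

| run | time / h | [target] / M |
|---|---|---|
| summer run | 2.1 | 0.0168 |
| summer run | 4.2 | 0.0310 |
| summer run | 6.4 | 0.0423 |
| summer run | 8.5 | 0.0507 |
| summer run | 11 | 0.0575 |
| summer run | 13 | 0.0604 |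
| summer run | 15 | 0.0626 |
| summer run | 17 | 0.0636 |
| spring run | 2.1 | 0.0116 |
| spring run | 4.2 | 0.0212 |
| spring run | 6.4 | 0.0314 |
| spring run | 8.5 | 0.0375 |
| spring run | 11 | 0.0435 |
| spring run | 13 | 0.0456 |
| spring run | 15 | 0.0483 |
| spring run | 17 | 0.0491 |
| autumn run | 2.1 | 0.0088 |
| autumn run | 4.2 | 0.0180 |
| autumn run | 6.4 | 0.0250 |
| autumn run | 8.5 | 0.0313 |
| autumn run | 11 | 0.0373 |
| autumn run | 13 | 0.0413 |
| autumn run | 15 | 0.0447 |
| autumn run | 17 | 0.0474 |
| noon run | 2.1 | 0.0312 |
| noon run | 4.2 | 0.0558 |
| noon run | 6.4 | 0.0724 |
| noon run | 8.5 | 0.0811 |
| noon run | 11 | 0.0856 |
| noon run | 13 | 0.0872 |
| noon run | 15 | 0.0878 |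
| noon run | 17 | 0.0878 |

(scatter of a reading: 4 × 10⁻⁴ M)

- Overall: substrate + reagent -> target, with free catalyst as catalyst.
- Constant volume, constant temperature.
- "The second partner" is reagent.
- An order is taken over about fifteen percent of the charge, up and down.

- the exponent of [free catalyst] in the starting rate at the charge of the summer run (at the point where two percent of the substrate have become target)
- the exponent of [reagent] in the starting rate at the charge of the summer run (at the point where two percent of the substrate have become target)
- target in the dawn run at 17 h, as a share of the substrate charged
- which of these the readings show (the catalyst rests as a dimer / the catalyst wakes slowly / the product reacts on with the second partner / two substrates go astray together / nothing beyond the main steps / the product kills the catalyst)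

1. Start. Over the first interval, target forms at 0.00800 M h⁻¹ in summer and 0.0149 M h⁻¹ in noon, about twice the summer rate on doubled catalyst. Taken across these wide steps, the first readings give a catalyst exponent of 0.893 and, from autumn against summer, a reagent exponent of 0.904.

2. What slows it. Define the astray ratio as the substrate charged that has not become target by 17 h, per unit of target; it counts any substrate still unturned at that time along with substrate lost, and so stands in for the summed rate of loss over the summed rate of target. In summer it is 1.36, and in noon 0.708, lower by a factor of 1.92. In spring it is 0.833, less than in summer on less substrate, though with less reagent as well. Read together, noon and spring fit a loss that competes with the catalyst and eases with falling substrate, as two substrates going astray together would in a step second order in substrate.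

3. Factors for dawn. The ratio is taken as inverse to catalyst and reagent. Dawn has summer's reagent, so the factors to reckon are catalyst and substrate: its catalyst divides the ratio by 3.00, and its substrate is a third of summer's. If the target rate ignores substrate, with a substrate-bound resting state, the ratio falls with the square of that factor and reaches 0.0503. If the target rate is first order in substrate, it reaches 0.151.

4. End. The share made into target is one over one plus the ratio, so the two ends give 95.2% and 86.9%. Joining them by their geometric mean gives a ratio of 0.0871 and a share of 92.0%.

The forecast gives 0.95 for catalyst, 0.93 for reagent, 90% for dawn, less than the share reckoned here, and names two substrates go astray together, with “side path about a quarter of that at the start and fading”.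

The flask gives 91.1% for dawn at 17 h, with exponents 0.86 for catalyst and 0.75 for reagent, and the readings show two substrates go astray together.

    free catalyst + substrate → loaded catalyst + by-product (32.29 M⁻¹ h⁻¹)
    loaded catalyst + reagent → target + free catalyst (4.428 M⁻¹ h⁻¹)
    2 substrate → homo dimer (1.660 M⁻¹ h⁻¹)

That dawn share is an astray ratio of 0.0973, above the joined 0.0871 and below the first-order end. Early in summer the apparent order in substrate is 0.28, between the zero and first orders of the two ends. Carried from summer to spring, with the same catalyst, the reagent factor and the joined substrate factor, the ratio becomes 0.861. That gives a share of 53.7%, and the spring reading at 17 h is 54.6%.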